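Assumption: the SMILES is taken literally and read with germacrane numbering (lactone oxygen on C6, ester on C8, primes for the C8 acyl chain), i.e. 1R,6S,7R,8S,3′R, C3 and C6 cis on the C4=C5 bond, and a cis-fused lactone (C6–O and C7–C11 cis).

**Retrosynthetic overview**
- Lactone ring last: C6–O to C12 acyl closure of a cis 6-hydroxy 12-methyl ester, in the same flask as the macrocyclisation (as 6-hydroxylated germacrene acids lactonise).
- Ten-membered ring: the C6–C7 bond (the bond farnesyl diphosphate forms between its C1 and C10), closed by adding a C13/C11/C7 allylchromium to the C6 enal of the complete, unprotected seco chain; C6 and C7 are set from C8.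
- Seco chain: C1–C10 by asymmetric Ni/Cr alkenylation (sets C1), C7–C11 by vinylalumination, C8–O by esterification, C8–C9 by asymmetric 2-bromoallylation (sets C8).
- West aldehyde (C1–C6, C15) by a Horner–Wadsworth–Emmons reaction that fixes the C4=C5 geometry; side-chain acid (C3′) from L-glycerate by alkyne hydroxycarbonylation.
- Ring order: carbocycle first, then the γ-lactone.

**Route**

Step 1
Reactants: 1 triethyl phosphonoacetate; 2 allyl bromide
Product: 3 ethyl 2-(diethoxyphosphoryl)pent-4-enoate (racemic)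
Conditions: NaH, THF, 0 °C to rt
Reagents that add atoms: none
Why: SN2 C-alkylation of the stabilised phosphonoacetate anion; the new centre is destroyed in step 2.

Step 2
Reactants: 3 ethyl 2-(diethoxyphosphoryl)pent-4-enoate; 4 2,2-dimethoxyacetaldehyde (dried from the commercial aqueous solution)
Product: 5 ethyl (2E)-4,4-dimethoxy-2-(prop-2-en-1-yl)but-2-enoate
Conditions: NaH, THF, 0 °C to rt
Reagents that add atoms: none
Why: Horner–Wadsworth–Emmons olefination, whose reversible addition puts the ester trans to the bulky dimethoxymethyl group (E), so that C6 ends cis to C3 and trans to C15 as the target requires.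

Step 3
Reactants: 5 ethyl (2E)-4,4-dimethoxy-2-(prop-2-en-1-yl)but-2-enoate
Product: 6 (2E)-4,4-dimethoxy-2-(prop-2-en-1-yl)but-2-en-1-ol
Conditions: i-Bu2AlH (2.3 equiv), CH2Cl2, −78 °C
Reagents that add atoms: none
Why: Hydride 1,2-reduction of the conjugated ester to the allylic alcohol; acetal and alkenes are inert and the alkene geometry is kept.

Step 4
Reactants: 6 (2E)-4,4-dimethoxy-2-(prop-2-en-1-yl)but-2-en-1-ol
Product: 7 (2E)-4,4-dimethoxy-2-(prop-2-en-1-yl)but-2-en-1-yl acetate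
Conditions: Ac2O, pyridine, DMAP (cat.), CH2Cl2, 0 °C
Reagents that add atoms: acetic anhydride `CC(=O)OC(C)=O`
Why: Standard O-acetylation that installs the C15 acetate of the target early.

Step 5
Reactants: 7 (2E)-4,4-dimethoxy-2-(prop-2-en-1-yl)but-2-en-1-yl acetate
Product: 10 (2E)-4,4-dimethoxy-2-(3-oxopropyl)but-2-en-1-yl acetate, via alkylborane 8 (not isolated), via borinate ester 9 (not isolated)
Conditions: 9-BBN, THF, 0 °C to rt; then N-methylmorpholine N-oxide (6 equiv), 4 Å sieves, (n-Pr4N)RuO4 (5 mol%), CH2Cl2, rt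
Reagents that add atoms: N-methylmorpholine N-oxide `C[N+]1([O-])CCOCC1`
Why: Anti-Markovnikov hydroboration of the only monosubstituted alkene, then one-pot amine-oxide B–C oxidation and Ley–Griffith perruthenate oxidation of the borinate to the C1 aldehyde.

Step 6
Reactants: 11 methyl (4S)-2,2-dimethyl-1,3-dioxolane-4-carboxylate; 12 dimethyl (1-diazo-2-oxopropyl)phosphonate
Product: 14 (4R)-4-ethynyl-2,2-dimethyl-1,3-dioxolane, via aldehyde 13 (not isolated)
Conditions: i-Bu2AlH (1.1 equiv), CH2Cl2, −78 °C; then MeOH, K2CO3, 12, 0 °C to rt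
Reagents that add atoms: none
Why: Partial ester reduction and one-pot Ohira–Bestmann (Seyferth–Gilbert) homologation; the dioxolane centre is untouched (S becomes R only through CIP ranking) and becomes C3′.

Step 7
Reactants: 14 (4R)-4-ethynyl-2,2-dimethyl-1,3-dioxolane
Product: 15 2-[(4R)-2,2-dimethyl-1,3-dioxolan-4-yl]prop-2-enoic acid
Conditions: Pd(OAc)2 (0.5 mol%), 2-(diphenylphosphino)pyridine (10 mol%), CH3SO3H (5 mol%), CO (20 bar), H2O (5 equiv), acetone, 45 °C
Reagents that add atoms: carbon monoxide `[C-]#[O+]`; water `O`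
Why: Palladium hydride Markovnikov hydroxycarbonylation (Drent-type pyridylphosphine catalyst) places the carboxyl on the internal alkyne carbon, and the excess pyridylphosphine buffers the acid so the acetonide survives.

Step 8
Reactants: 16 (E)-cinnamaldehyde; 17 2,3-dibromoprop-1-ene
Product: 18 (1E,3S)-5-bromo-1-phenylhexa-1,5-dien-3-ol
Conditions: CrCl2 (10 mol%), Kishi-type chiral 2-(4-isopropyl-4,5-dihydrooxazol-2-yl)aryl sulfonamide ligand (11 mol%, the antipode that gives 3S), Et3N (20 mol%), Fe(C11H19O2)3 (iron tris(2,2,6,6-tetramethylheptane-3,5-dionate), 5 mol%), Mn (2 equiv), Zr(C5H5)2Cl2 (1.2 equiv), THF, 0 °C to rt; aqueous work-up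
Reagents that add atoms: none
Why: Catalytic asymmetric Nozaki–Hiyama 2-haloallylation in which divalent chromium reduces only the allylic C–Br and the chiral chromium sulfonamide selects the aldehyde face, setting C8 (S); the styryl group is a masked C7 aldehyde.

Step 9
Reactants: 18 (1E,3S)-5-bromo-1-phenylhexa-1,5-dien-3-ol; 15 2-[(4R)-2,2-dimethyl-1,3-dioxolan-4-yl]prop-2-enoic acid
Product: 19 (1E,3S)-5-bromo-1-phenylhexa-1,5-dien-3-yl 2-[(4R)-2,2-dimethyl-1,3-dioxolan-4-yl]prop-2-enoate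
Conditions: DCC (1.2 equiv), DMAP (0.1 equiv), CH2Cl2, 0 °C to rt
Reagents that add atoms: none
Why: Steglich esterification with retention at C8; the acid has no epimerisable α-centre.

Step 10
Reactants: 19 (1E,3S)-5-bromo-1-phenylhexa-1,5-dien-3-yl 2-[(4R)-2,2-dimethyl-1,3-dioxolan-4-yl]prop-2-enoate
Product: 20 (2S)-4-bromo-1-oxopent-4-en-2-yl 2-[(4R)-2,2-dimethyl-1,3-dioxolan-4-yl]prop-2-enoate
Conditions: O3, CH2Cl2, −78 °C (Sudan Red 7B end point); then Me2S, −78 °C to rt; used crude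
Reagents that add atoms: ozone `[O-][O+]=O`
Why: Chemoselective ozonolysis of the electron-rich styryl alkene in preference to the electron-poor vinyl bromide and acrylate, with reductive work-up to the C7 aldehyde.

Step 11
Reactants: 20 (2S)-4-bromo-1-oxopent-4-en-2-yl 2-[(4R)-2,2-dimethyl-1,3-dioxolan-4-yl]prop-2-enoate; 21 methyl propiolate
Product: 23 methyl (4S)-6-bromo-4-({2-[(4R)-2,2-dimethyl-1,3-dioxolan-4-yl]prop-2-enoyl}oxy)-3-hydroxy-2-methylidenehept-6-enoate (C3 epimer mixture), via vinylalane 22 (not isolated)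
Conditions: i-Bu2AlH (1.6 equiv), N-methylmorpholine N-oxide (1.6 equiv), THF, 0 °C, then 21 (1.7 equiv), 0 °C; then 20, 0 °C to rt
Reagents that add atoms: none
Why: Hydroalumination of the propiolate gives α-aluminoacrylate 22, which adds 1,2 to the aldehyde (vinylalumination, a base-free Baylis–Hillman equivalent); the new C7 carbinol is an epimer mixture that step 13 erases.

Step 12
Reactants: 23 methyl (4S)-6-bromo-4-({2-[(4R)-2,2-dimethyl-1,3-dioxolan-4-yl]prop-2-enoyl}oxy)-3-hydroxy-2-methylidenehept-6-enoate; 10 (2E)-4,4-dimethoxy-2-(3-oxopropyl)but-2-en-1-yl acetate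
Product: 24 methyl (4S,7R,10E)-10-(acetoxymethyl)-4-({2-[(4R)-2,2-dimethyl-1,3-dioxolan-4-yl]prop-2-enoyl}oxy)-3-hydroxy-12,12-dimethoxy-2,6-dimethylidene-7-[(triethylsilyl)oxy]dodec-10-enoate (C3 epimer mixture)
Conditions: CrCl2 (15 mol%), Kishi-type chiral oxazoline sulfonamide ligand (17 mol%, the antipode that gives 7R), 1,8-bis(dimethylamino)naphthalene (17 mol%), NiCl2(2,9-dimethyl-1,10-phenanthroline) (3 mol%), Mn (2 equiv), LiCl (2 equiv), Et3SiCl (2 equiv), MeCN, rt
Reagents that add atoms: chlorotriethylsilane `CC[Si](Cl)(CC)CC`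
Why: Catalytic asymmetric Nozaki–Hiyama–Kishi alkenylation in which zerovalent nickel activates the vinyl bromide and the chiral chromium sulfonamide adds it to the aliphatic aldehyde under reagent control (C1 = R), while Et3SiCl turns the catalyst over by silylating the chromium alkoxide so that C1–O emerges protected and the hindered, hydrogen-bonded C7 hydroxyl (no amine base present) stays free.

Step 13
Reactants: 24 (the C1 triethylsilyl ether from step 12)
Product: 25 methyl (2Z,4S,7R,10E)-10-(acetoxymethyl)-2-(bromomethyl)-4-({2-[(4R)-2,2-dimethyl-1,3-dioxolan-4-yl]prop-2-enoyl}oxy)-12,12-dimethoxy-6-methylidene-7-[(triethylsilyl)oxy]dodeca-2,10-dienoate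
Conditions: N-bromosuccinimide (1.5 equiv) and Me2S (1.8 equiv) premixed, CH2Cl2, −20 °C; then 24, 0 °C to rt
Reagents that add atoms: N-bromosuccinimide `O=C1CCC(=O)N1Br`
Why: Corey–Kim-type activation of the Baylis–Hillman hydroxyl and SN2′ delivery of bromide give the conjugated allylic bromide, with A(1,3) strain favouring the Z isomer (C8 cis to CH2Br) needed for a syn addition in step 15.

Step 14
Reactants: 25 (the protected allylic bromide from step 13)
Product: 26 methyl (2Z,4S,7R,10E)-10-(acetoxymethyl)-2-(bromomethyl)-4-{[(3R)-3,4-dihydroxy-2-methylidenebutanoyl]oxy}-7-hydroxy-6-methylidene-12-oxododeca-2,10-dienoate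
Conditions: CF3CO2H/H2O/THF (1:2:6), 0 °C to rt
Reagents that add atoms: water `O`
Why: One acid hydrolysis removes the silyl ether, the dimethyl acetal (freeing the C6 enal) and the acetonide; the allylic bromide, the acetate and the acid-stable dihydroxy acrylate ester survive dilute non-nucleophilic acid.

Step 15
Reactants: 26 (the unprotected seco aldehyde allylic bromide from step 14)
Product: 28 (1R,4E,6S,7R,8S)-15-acetoxy-8-{[(3R)-3,4-dihydroxy-2-methylidenebutanoyl]oxy}-1-hydroxygermacra-4,10(14),11(13)-trien-12,6-olide (CNP0245550.1), via hydroxy ester 27 (not isolated)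
Conditions: CrCl2 (10 equiv), THF/DMF (4:1), slow addition of 26 to 1.5 mM, rt; aqueous NH4Cl work-up, then silica gel, CH2Cl2, rt to complete lactonisation
Reagents that add atoms: none
Why: Intramolecular Nozaki–Hiyama allylation then lactonisation, in which divalent chromium turns the allylic bromide into a 2-(methoxycarbonyl)allylchromium that adds through C7 to the C6 enal in a chair Zimmerman–Traxler transition state, where the Z γ-substituent gives the syn (6,7-cis) adduct and bond formation anti to the C8 acyloxy group (H-8 eclipsing the allyl unit, tether on the attacking face) gives 6S,7S, after which the cis γ-hydroxy ester closes to the lactone with loss of methanol.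

**Compound list**

1 | triethyl phosphonoacetate | `CCOC(=O)CP(=O)(OCC)OCC` | starting material
2 | allyl bromide | `C=CCBr` | starting material
3 | ethyl 2-(diethoxyphosphoryl)pent-4-enoate (racemic) | `CCOC(=O)C(CC=C)P(=O)(OCC)OCC` | intermediate
4 | 2,2-dimethoxyacetaldehyde | `COC(OC)C=O` | starting material
5 | ethyl (2E)-4,4-dimethoxy-2-(prop-2-en-1-yl)but-2-enoate | `CCOC(=O)/C(CC=C)=C/C(OC)OC` | intermediate
6 | (2E)-4,4-dimethoxy-2-(prop-2-en-1-yl)but-2-en-1-ol | `OC/C(CC=C)=C/C(OC)OC` | intermediate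
7 | (2E)-4,4-dimethoxy-2-(prop-2-en-1-yl)but-2-en-1-yl acetate | `CC(=O)OC/C(CC=C)=C/C(OC)OC` | intermediate
8 | (2E)-2-[3-(9-borabicyclo[3.3.1]nonan-9-yl)propyl]-4,4-dimethoxybut-2-en-1-yl acetate | `CC(=O)OC/C(CCCB1C2CCCC1CCC2)=C/C(OC)OC` | intermediate
9 | (2E)-2-[3-(9-borabicyclo[3.3.1]nonan-9-yloxy)propyl]-4,4-dimethoxybut-2-en-1-yl acetate | `CC(=O)OC/C(CCCOB1C2CCCC1CCC2)=C/C(OC)OC` | intermediate
10 | (2E)-4,4-dimethoxy-2-(3-oxopropyl)but-2-en-1-yl acetate | `CC(=O)OC/C(CCC=O)=C/C(OC)OC` | intermediate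
11 | methyl (4S)-2,2-dimethyl-1,3-dioxolane-4-carboxylate | `COC(=O)[C@@H]1COC(C)(C)O1` | starting material
12 | dimethyl (1-diazo-2-oxopropyl)phosphonate | `COP(=O)(OC)C(=[N+]=[N-])C(C)=O` | starting material
13 | (4S)-2,2-dimethyl-1,3-dioxolane-4-carbaldehyde | `O=C[C@@H]1COC(C)(C)O1` | intermediate
14 | (4R)-4-ethynyl-2,2-dimethyl-1,3-dioxolane | `C#C[C@@H]1COC(C)(C)O1` | intermediate
15 | 2-[(4R)-2,2-dimethyl-1,3-dioxolan-4-yl]prop-2-enoic acid | `OC(=O)C(=C)[C@@H]1COC(C)(C)O1` | intermediate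
16 | (E)-cinnamaldehyde | `O=C/C=C/c1ccccc1` | starting material
17 | 2,3-dibromoprop-1-ene | `C=C(Br)CBr` | starting material
18 | (1E,3S)-5-bromo-1-phenylhexa-1,5-dien-3-ol | `C=C(Br)C[C@H](O)/C=C/c1ccccc1` | intermediate
19 | (1E,3S)-5-bromo-1-phenylhexa-1,5-dien-3-yl 2-[(4R)-2,2-dimethyl-1,3-dioxolan-4-yl]prop-2-enoate | `C=C(Br)C[C@H](OC(=O)C(=C)[C@@H]1COC(C)(C)O1)/C=C/c1ccccc1` | intermediate
20 | (2S)-4-bromo-1-oxopent-4-en-2-yl 2-[(4R)-2,2-dimethyl-1,3-dioxolan-4-yl]prop-2-enoate | `C=C(Br)C[C@H](OC(=O)C(=C)[C@@H]1COC(C)(C)O1)C=O` | intermediate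
21 | methyl propiolate | `C#CC(=O)OC` | starting material
22 | methyl 2-[bis(2-methylpropyl)alumanyl]prop-2-enoate | `COC(=O)C(=C)[Al](CC(C)C)CC(C)C` | intermediate
23 | methyl (4S)-6-bromo-4-({2-[(4R)-2,2-dimethyl-1,3-dioxolan-4-yl]prop-2-enoyl}oxy)-3-hydroxy-2-methylidenehept-6-enoate (C3 epimer mixture) | `COC(=O)C(=C)C(O)[C@H](CC(Br)=C)OC(=O)C(=C)[C@@H]1COC(C)(C)O1` | intermediate
24 | methyl (4S,7R,10E)-10-(acetoxymethyl)-4-({2-[(4R)-2,2-dimethyl-1,3-dioxolan-4-yl]prop-2-enoyl}oxy)-3-hydroxy-12,12-dimethoxy-2,6-dimethylidene-7-[(triethylsilyl)oxy]dodec-10-enoate (C3 epimer mixture) | `COC(OC)/C=C(/COC(C)=O)CC[C@@H](O[Si](CC)(CC)CC)C(=C)C[C@H](OC(=O)C(=C)[C@@H]1COC(C)(C)O1)C(O)C(=C)C(=O)OC` | intermediate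
25 | methyl (2Z,4S,7R,10E)-10-(acetoxymethyl)-2-(bromomethyl)-4-({2-[(4R)-2,2-dimethyl-1,3-dioxolan-4-yl]prop-2-enoyl}oxy)-12,12-dimethoxy-6-methylidene-7-[(triethylsilyl)oxy]dodeca-2,10-dienoate | `COC(OC)/C=C(/COC(C)=O)CC[C@@H](O[Si](CC)(CC)CC)C(=C)C[C@H](OC(=O)C(=C)[C@@H]1COC(C)(C)O1)/C=C(\CBr)C(=O)OC` | intermediate
26 | methyl (2Z,4S,7R,10E)-10-(acetoxymethyl)-2-(bromomethyl)-4-{[(3R)-3,4-dihydroxy-2-methylidenebutanoyl]oxy}-7-hydroxy-6-methylidene-12-oxododeca-2,10-dienoate | `O=C/C=C(/COC(C)=O)CC[C@@H](O)C(=C)C[C@H](OC(=O)C(=C)[C@@H](O)CO)/C=C(\CBr)C(=O)OC` | intermediate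
27 | methyl (1R,4E,6S,7S,8S)-15-acetoxy-8-{[(3R)-3,4-dihydroxy-2-methylidenebutanoyl]oxy}-1,6-dihydroxygermacra-4,10(14),11(13)-trien-12-oate (C6–OH and C7 side chain cis) | `O[C@H]1/C=C(/COC(C)=O)CC[C@@H](O)C(=C)C[C@H](OC(=O)C(=C)[C@@H](O)CO)[C@H]1C(=C)C(=O)OC` | intermediate
28 | (1R,4E,6S,7R,8S)-15-acetoxy-8-{[(3R)-3,4-dihydroxy-2-methylidenebutanoyl]oxy}-1-hydroxygermacra-4,10(14),11(13)-trien-12,6-olide (CNP0245550.1) | `C=C1C(=O)O[C@H]2/C=C(/COC(C)=O)CC[C@@H](O)C(=C)C[C@H](OC(=O)C(=C)[C@@H](O)CO)[C@@H]12` | target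

**Step count and risks**

Total steps: 15. Longest linear sequence: 9 steps (steps 1, 2, 3, 4, 5, 12, 13, 14, 15; the side-chain line through steps 6, 7, 9–15 is equally long).

Steps most likely to fail:

1. Step 15 (macrocyclisation and lactonisation). The risks are protonolysis of the allylchromium by the three free hydroxyls, oligomerisation, and a ring-strain override of the syn/anti-to-acyloxy preference. The fallback sets out from 25 and comes back at 27. Copper-catalysed borylation of the allylic bromide (bis(pinacolato)diboron, CuCl, LiOt-Bu, THF, −20 °C) gives the pinacol allylboronate F1. Aqueous trifluoroacetic acid then removes silyl ether, acetal and acetonide to give the seco aldehyde boronate F2. Its allylboron unit adds to the C6 aldehyde without any metal through a closed chair transition state (stereospecific for the same syn adduct, proton-tolerant). Aqueous work-up of the borate gives 27, which lactonises to 28.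

2. Step 12 (Ni/Cr coupling with in situ silylation). The risks are partial silylation of the free C7 hydroxyl and imperfect catalyst control at C1. The fallback sets out from 23 and comes back at 24. The C7 hydroxyl is first capped (Me3SiCl, imidazole, CH2Cl2) as the trimethylsilyl ether F3. The same coupling with 10 then gives the bis-silyl ether F4. Citric acid in methanol at 0 °C cleaves only the far more labile trimethylsilyl group and returns 24.

3. Step 11 (vinylalumination of the α-acyloxy aldehyde). The risks are acyl migration in the aluminium alkoxide and epimerisation of C8. The fallback sets out from 20 and comes back at 23. A kinetic aldol addition of the lithium enolate of methyl 3-(phenylselanyl)propanoate (LiN(i-Pr)2, THF, −78 °C, cold quench) gives the selenide aldol F5. Oxidation with H2O2/pyridine at 0 °C and selenoxide syn-elimination then unveil the acrylate and give 23.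

Further compounds

F1 | step 15 | methyl (2E,4S,7R,10E)-10-(acetoxymethyl)-4-({2-[(4R)-2,2-dimethyl-1,3-dioxolan-4-yl]prop-2-enoyl}oxy)-12,12-dimethoxy-6-methylidene-2-[(4,4,5,5-tetramethyl-1,3,2-dioxaborolan-2-yl)methyl]-7-[(triethylsilyl)oxy]dodeca-2,10-dienoate | `COC(OC)/C=C(/COC(C)=O)CC[C@@H](O[Si](CC)(CC)CC)C(=C)C[C@H](OC(=O)C(=C)[C@@H]1COC(C)(C)O1)/C=C(\CB1OC(C)(C)C(C)(C)O1)C(=O)OC`
F2 | step 15 | methyl (2E,4S,7R,10E)-10-(acetoxymethyl)-4-{[(3R)-3,4-dihydroxy-2-methylidenebutanoyl]oxy}-7-hydroxy-6-methylidene-12-oxo-2-[(4,4,5,5-tetramethyl-1,3,2-dioxaborolan-2-yl)methyl]dodeca-2,10-dienoate | `O=C/C=C(/COC(C)=O)CC[C@@H](O)C(=C)C[C@H](OC(=O)C(=C)[C@@H](O)CO)/C=C(\CB1OC(C)(C)C(C)(C)O1)C(=O)OC`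
F3 | step 12 | methyl (4S)-6-bromo-4-({2-[(4R)-2,2-dimethyl-1,3-dioxolan-4-yl]prop-2-enoyl}oxy)-2-methylidene-3-[(trimethylsilyl)oxy]hept-6-enoate (C3 epimer mixture) | `COC(=O)C(=C)C(O[Si](C)(C)C)[C@H](CC(Br)=C)OC(=O)C(=C)[C@@H]1COC(C)(C)O1`
F4 | step 12 | methyl (4S,7R,10E)-10-(acetoxymethyl)-4-({2-[(4R)-2,2-dimethyl-1,3-dioxolan-4-yl]prop-2-enoyl}oxy)-12,12-dimethoxy-2,6-dimethylidene-7-[(triethylsilyl)oxy]-3-[(trimethylsilyl)oxy]dodec-10-enoate (C3 epimer mixture) | `COC(OC)/C=C(/COC(C)=O)CC[C@@H](O[Si](CC)(CC)CC)C(=C)C[C@H](OC(=O)C(=C)[C@@H]1COC(C)(C)O1)C(O[Si](C)(C)C)C(=C)C(=O)OC`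
F5 | step 11 | methyl (4S)-6-bromo-4-({2-[(4R)-2,2-dimethyl-1,3-dioxolan-4-yl]prop-2-enoyl}oxy)-3-hydroxy-2-[(phenylselanyl)methyl]hept-6-enoate (C2 and C3 epimer mixture) | `COC(=O)C(C[Se]c1ccccc1)C(O)[C@H](CC(Br)=C)OC(=O)C(=C)[C@@H]1COC(C)(C)O1`
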